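**Plan**

- Enabling feature: the oxygen on C7 (benzylic carbinol carbon on ring A) and C9 (the CH2OH carbon on C8, which carries ring B) stand 1,3 to each other across the C7–C8 bond between the two aryl groups. This is the pattern left when an E-stilbene of rings A and B takes up formaldehyde carbon at C8 and oxygen at C7. The ring C/ring D dihydrobenzofuran (O1–C2–C3–CH2OH) is the same unit closed onto the ring C phenol, so one dioxane supplies both halves.
- Cuts: lactone Cα–CH2(ring C) (enolate alkylation); ring B–CH2 on lactone Cβ (aryl Grignard opening of a cyclopropane-fused lactone); benzofuran O1–C2; C8–C9 and C7–O (Prins) and C7=C8 (olefination) in the shared diarylpropane unit.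
- Forward: stilbene 6 → trans-dioxane 8 (first ring) → triol 11. Triol 11 is divided into aryl bromide 13 (ring A/B half) and, after closure of the dihydrobenzofuran, benzylic bromide 18 (ring C/D half). The butyrolactone comes from cyclopropane lactone 21, opened by the Grignard reagent of 13 and then alkylated with 18; desilylation and hydrogenolysis finish.
- Stereochemistry: C7/C8 (and with them benzofuran C3) from the catalyst-controlled Prins addition to the E-alkene; benzofuran C2 from trans-selective ring closure under control of C3; lactone Cβ from (S)-epichlorohydrin; lactone Cα from alkylation anti to the Cβ substituent.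

Key step: step 5

Remark: the sense of induction of the confined acid on a 1,2-diaryl alkene cannot be predicted; the catalyst antipode that gives (4S,5S)-8 is to be fixed in a trial run, both antipodes being accessible from (R)- or (S)-BINOL.
Remark: formaldehyde 7 is handled as dry paraformaldehyde throughout.

**Route**

Step 1
Reactants: 1 5-bromo-2-hydroxy-3-methoxybenzaldehyde
Product: 2 4-bromo-2-formyl-6-methoxyphenyl 4-methylbenzenesulfonate
Conditions: TsCl, Et3N, DMAP (cat.), CH2Cl2, 0 °C → rt
Reagents that add atoms: 4-toluenesulfonyl chloride, Cc1ccc(cc1)S(Cl)(=O)=O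
Why: Phenol O-sulfonylation gives a group that withstands the olefination base and the acid of step 5, cannot migrate to a neighbouring alkoxide (unlike an acyl group) and makes ring B the electron-poorer aryl group.

Step 2
Reactants: 3 [4-(benzyloxy)-3-methoxyphenyl]methanol
Product: 4 1-(benzyloxy)-4-(bromomethyl)-2-methoxybenzene
Conditions: PBr3, CH2Cl2, 0 °C
Reagents that add atoms: phosphorus tribromide, BrP(Br)Br
Why: Conversion of a benzylic alcohol into the bromide by SN2 displacement of its phosphite ester, routine for alkoxybenzyl alcohols.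

Step 3
Reactants: 4 1-(benzyloxy)-4-(bromomethyl)-2-methoxybenzene
Product: 5 diethyl [4-(benzyloxy)-3-methoxybenzyl]phosphonate
Conditions: P(OEt)3 (neat), 130 °C
Reagents that add atoms: triethyl phosphite, CCOP(OCC)OCC
Why: Michaelis–Arbuzov reaction of a reactive benzylic bromide, driven by loss of bromoethane.

Step 4
Reactants: 5 diethyl [4-(benzyloxy)-3-methoxybenzyl]phosphonate; 2 4-bromo-2-formyl-6-methoxyphenyl 4-methylbenzenesulfonate
Product: 6 2-[(E)-2-(4-benzyloxy-3-methoxyphenyl)ethenyl]-4-bromo-6-methoxyphenyl 4-methylbenzenesulfonate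
Conditions: NaH, THF, 0 °C → rt
Reagents that add atoms: none
Why: Horner–Wadsworth–Emmons olefination of a semi-stabilised benzylphosphonate anion with an aromatic aldehyde, which should give the E-stilbene through reversible addition and elimination from the anti adduct, the aryl sulfonate being inert to the phosphonate anion.

Step 5
Reactants: 6 (E)-stilbene sulfonate; 7 formaldehyde (as paraformaldehyde, two units incorporated)
Product: 8 (4S,5S)-4-[4-(benzyloxy)-3-methoxyphenyl]-5-[5-bromo-3-methoxy-2-(tosyloxy)phenyl]-1,3-dioxane (trans)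
Conditions: confined BINOL-derived N-triflyl imino-imidodiphosphate Brønsted acid (5 mol%), paraformaldehyde (5 equiv), CHCl3, 25 °C
Reagents that add atoms: none
Why: Proposed new method: the confined chiral acid protonates a formaldehyde oligomer whose terminal CH2=O+ carbon adds to C8 (the alkene carbon beside ring B) while charge builds at C7, where the para-benzyloxy group of ring A stabilises it, and the hemiformal hydroxyl of the same oligomer then closes on C7, so that C8–C9 and C7–O form in one asynchronous event (closest known reaction type: the imino-imidodiphosphate-catalysed enantioselective Prins reaction of styrenes with paraformaldehyde to 4-aryl-1,3-dioxanes and the classical acid Prins reaction of 1-arylpropenes, not yet shown for 1,2-diaryl alkenes). The 1,3-dioxane closes in the 6-exo-trig mode by capture of the quinoid benzylic cation. C5 (= C8) is set by the alkene face that the catalyst pocket leaves open during C–C bond formation. C4 (= C7) follows from the E geometry and a chair-like closure that places both aryl groups equatorial, hence trans. The step needs regioselectivity, secured by donor ring A against sulfonate-deactivated ring B, and chemoselectivity for the alkene over the arenes and over the ortho oxygen, secured by the higher nucleophilicity of the p-alkoxystyrene π-bond and by the non-nucleophilic tosylate.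

Step 6
Reactants: 8 (4S,5S)-trans-dioxane
Product: 10 (1S,2S)-1-[4-(benzyloxy)-3-methoxyphenyl]-2-[5-bromo-3-methoxy-2-(tosyloxy)phenyl]propane-1,3-diol, via alkoxymethylpyridinium triflate 9 (not isolated)
Conditions: Me3SiOTf, 2,2'-bipyridyl, CH2Cl2, 0 °C → rt; then H2O
Reagents that add atoms: none
Why: Methylene-acetal cleavage with silyl triflate/2,2'-bipyridyl, in which silylation of the less hindered acetal oxygen opens the ring, the pyridine traps the oxocarbenium ion as an N-(alkoxymethyl)pyridinium salt and water hydrolyses it, under buffered conditions that should leave the benzylic C7–O bond, the sulfonate and the benzyl ether intact.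

Step 7
Reactants: 10 (1S,2S)-diol tosylate
Product: 11 (1S,2S)-1-[4-(benzyloxy)-3-methoxyphenyl]-2-(5-bromo-2-hydroxy-3-methoxyphenyl)propane-1,3-diol
Conditions: KOH, MeOH/THF/H2O, 65 °C; then aq. NH4Cl
Reagents that add atoms: none
Why: Alkaline hydrolysis of the aryl sulfonate (hydroxide attack at sulfur) frees the ring B phenol, while diol, aryl bromide and benzyl ether are inert to base; 11 is the branch point for both halves.

Step 8
Reactants: 11 (1S,2S)-phenol diol
Product: 12 (1S,2S)-1-[4-(benzyloxy)-3-methoxyphenyl]-2-[2-(benzyloxy)-5-bromo-3-methoxyphenyl]propane-1,3-diol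
Conditions: BnBr, K2CO3, DMF, rt
Reagents that add atoms: benzyl bromide, BrCc1ccccc1
Why: Williamson ether synthesis, chemoselective because carbonate deprotonates only the phenol.

Step 9
Reactants: 12 (1S,2S)-dibenzyl ether diol
Product: 13 1,3-bis(tert-butyldimethylsilyl) ether of 12
Conditions: TBSOTf, 2,6-lutidine, CH2Cl2, −20 → 0 °C
Reagents that add atoms: tert-butyldimethylsilyl triflate, CC(C)(C)[Si](C)(C)OS(=O)(=O)C(F)(F)F
Why: Silyl ether formation with the silyl triflate, reactive enough for the hindered benzylic secondary hydroxyl, with lutidine buffering against benzylic ionisation.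

Step 10
Reactants: 11 (1S,2S)-phenol diol
Product: 14 [(2R,3S)-2-(4-benzyloxy-3-methoxyphenyl)-5-bromo-7-methoxy-2,3-dihydro-1-benzofuran-3-yl]methanol
Conditions: TsOH·H2O (10 mol%), CH2Cl2 (high dilution), 0 °C → rt
Reagents that add atoms: none
Why: Acid-catalysed dehydrative cycloetherification (SN1, 5-exo-trig capture of the p-benzyloxybenzylic cation by the ortho phenol), in which only C7 can ionise and the reversible closure should give the 2,3-trans dihydrobenzofuran because the aryl group avoids the C3 hydroxymethyl group, so that C2 (R) is set by C3 with net inversion at the former C7.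

Step 11
Reactants: 14 (2R,3S)-dihydrobenzofuran alcohol
Product: 15 tert-butyldimethylsilyl ether of 14
Conditions: TBSCl, imidazole, DMF, rt
Reagents that add atoms: tert-butyldimethylsilyl chloride, CC(C)(C)[Si](C)(C)Cl
Why: Standard silylation of a primary alcohol.

Step 12
Reactants: 15 silyl ether of the bromo dihydrobenzofuran; 7 formaldehyde (dry paraformaldehyde)
Product: 17 [(2R,3S)-2-(4-benzyloxy-3-methoxyphenyl)-3-(tert-butyldimethylsilyloxymethyl)-7-methoxy-2,3-dihydro-1-benzofuran-5-yl]methanol, via aryllithium 16 (not isolated)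
Conditions: t-BuLi (2 equiv), THF, −78 °C; then paraformaldehyde, −78 °C → rt; then H2O
Reagents that add atoms: none
Why: Bromine–lithium exchange, faster than any deprotonation at −78 °C, followed by addition of the aryllithium to formaldehyde (hydroxymethylation).

Step 13
Reactants: 17 benzylic alcohol of the benzofuran half
Product: 18 (2R,3S)-2-(4-benzyloxy-3-methoxyphenyl)-5-(bromomethyl)-3-(tert-butyldimethylsilyloxymethyl)-7-methoxy-2,3-dihydro-1-benzofuran
Conditions: CBr4, PPh3, CH2Cl2, 0 °C
Reagents that add atoms: carbon tetrabromide, BrC(Br)(Br)Br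
Why: Appel reaction under neutral conditions, which spares the silyl ether and the benzylic ether bond of the dihydrobenzofuran.

Step 14
Reactants: 19 (S)-epichlorohydrin; 20 dimethyl malonate
Product: 21 methyl (1R,5S)-2-oxo-3-oxabicyclo[3.1.0]hexane-1-carboxylate
Conditions: NaOMe, MeOH, 0 °C → reflux
Reagents that add atoms: none
Why: Tandem malonate alkylation/cyclopropanation/lactonisation, in which the malonate anion opens the epoxide at its CH2, the alkoxide closes a new epoxide with loss of chloride, the second malonate anion opens it 3-exo-tet with inversion and the freed alkoxide lactonises onto the cis ester, so that the one stereocentre of 19 fixes both ring-fusion centres.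

Step 15
Reactants: 13 bis-silylated aryl bromide of the diol half; 21 cyclopropane lactone
Product: 24 methyl (3R,4S)-4-{3-[(1S,2S)-1-(4-benzyloxy-3-methoxyphenyl)-1,3-bis(tert-butyldimethylsilyloxy)propan-2-yl]-4-benzyloxy-5-methoxybenzyl}-2-oxotetrahydrofuran-3-carboxylate (3,4-trans; C3 epimerisable), via aryllithium 22 (not isolated), via arylmagnesium bromide 23 (not isolated)
Conditions: t-BuLi (2 equiv), THF, −78 °C; MgBr2·OEt2, −78 → −30 °C; CuI (10 mol%), 21 (1.3 equiv), −30 → 0 °C; AcOH quench
Reagents that add atoms: none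
Why: Copper-catalysed homoconjugate addition of an aryl Grignard reagent to a doubly activated cyclopropane, in which the aryl group attacks the unsubstituted cyclopropane CH2 and forms the ring B–CH2 bond while the untouched C5 stereocentre becomes lactone C4 (S).

Step 16
Reactants: 24 lactone ester
Product: 25 (4S)-4-{3-[(1S,2S)-1-(4-benzyloxy-3-methoxyphenyl)-1,3-bis(tert-butyldimethylsilyloxy)propan-2-yl]-4-benzyloxy-5-methoxybenzyl}dihydrofuran-2(3H)-one
Conditions: LiCl, H2O, DMSO, 130 °C
Reagents that add atoms: none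
Why: Krapcho demethoxycarbonylation (chloride SN2 at the methyl ester, then loss of CO2) removes the activating ester under neutral conditions without touching C4.

Step 17
Reactants: 25 (4S)-4-benzylbutyrolactone of the diol half; 18 benzylic bromide of the benzofuran half
Product: 27 tris-TBS tris-benzyl ether of the target with (3S,4S)-trans lactone, via lithium enolate 26 (not isolated)
Conditions: LiN(SiMe3)2, THF, −78 °C; then 18, DMPU, −78 → −40 °C
Reagents that add atoms: none
Why: Alkylation of the lactone lithium enolate with a benzylic bromide, which should enter anti to the C4 substituent and give the 3,4-trans lactone (3S), the usual outcome for 4-benzylbutyrolactones.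

Step 18
Reactants: 27 fully protected lactone
Product: 28 tris-benzyl ether of the target (ring A, ring B and ring D phenols benzylated)
Conditions: Bu4NF, AcOH, THF, rt
Reagents that add atoms: none
Why: Fluoride-mediated cleavage of the three silyl ethers, buffered with acetic acid so that the lactone is neither opened nor epimerised.

Step 19
Reactants: 28 tris-benzyl ether
Product: 29 CNP0199264.1
Conditions: H2 (1 atm), Pd/C, EtOAc/MeOH, rt
Reagents that add atoms: none
Why: Catalytic hydrogenolysis of the three aryl benzyl ethers under neutral conditions at ambient pressure, where the benzylic alcohol and the C2–O bond of the dihydrobenzofuran are normally retained.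

**Compound list**

1 | 5-bromo-2-hydroxy-3-methoxybenzaldehyde | COc1cc(Br)cc(C=O)c1O | starting material
2 | 4-bromo-2-formyl-6-methoxyphenyl 4-methylbenzenesulfonate | COc1cc(Br)cc(C=O)c1OS(=O)(=O)c1ccc(C)cc1 | intermediate
3 | [4-(benzyloxy)-3-methoxyphenyl]methanol | COc1cc(CO)ccc1OCc1ccccc1 | starting material
4 | 1-(benzyloxy)-4-(bromomethyl)-2-methoxybenzene | COc1cc(CBr)ccc1OCc1ccccc1 | intermediate
5 | diethyl [4-(benzyloxy)-3-methoxybenzyl]phosphonate | CCOP(=O)(Cc1ccc(OCc2ccccc2)c(OC)c1)OCC | intermediate
6 | 2-[(E)-2-(4-benzyloxy-3-methoxyphenyl)ethenyl]-4-bromo-6-methoxyphenyl 4-methylbenzenesulfonate | COc1cc(/C=C/c2cc(Br)cc(OC)c2OS(=O)(=O)c2ccc(C)cc2)ccc1OCc1ccccc1 | intermediate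
7 | formaldehyde (used as paraformaldehyde) | C=O | starting material
8 | (4S,5S)-4-[4-(benzyloxy)-3-methoxyphenyl]-5-[5-bromo-3-methoxy-2-(tosyloxy)phenyl]-1,3-dioxane | COc1cc([C@H]3OCOC[C@@H]3c2cc(Br)cc(OC)c2OS(=O)(=O)c2ccc(C)cc2)ccc1OCc1ccccc1 | intermediate
9 | 1-(alkoxymethyl)-2,2'-bipyridin-1-ium triflate of the opened acetal (C7–O–CH2–N+, C9–O–SiMe3; drawn as the regioisomer silylated at the primary oxygen) | COc1cc([C@@H](OC[n+]2ccccc2-c2ccccn2)[C@H](CO[Si](C)(C)C)c2cc(Br)cc(OC)c2OS(=O)(=O)c2ccc(C)cc2)ccc1OCc1ccccc1.[O-]S(=O)(=O)C(F)(F)F | intermediate (not isolated)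
10 | (1S,2S)-1-[4-(benzyloxy)-3-methoxyphenyl]-2-[5-bromo-3-methoxy-2-(tosyloxy)phenyl]propane-1,3-diol | COc1cc([C@@H](O)[C@H](CO)c2cc(Br)cc(OC)c2OS(=O)(=O)c2ccc(C)cc2)ccc1OCc1ccccc1 | intermediate
11 | (1S,2S)-1-[4-(benzyloxy)-3-methoxyphenyl]-2-(5-bromo-2-hydroxy-3-methoxyphenyl)propane-1,3-diol | COc1cc([C@@H](O)[C@H](CO)c2cc(Br)cc(OC)c2O)ccc1OCc1ccccc1 | intermediate
12 | (1S,2S)-1-[4-(benzyloxy)-3-methoxyphenyl]-2-[2-(benzyloxy)-5-bromo-3-methoxyphenyl]propane-1,3-diol | COc1cc([C@@H](O)[C@H](CO)c2cc(Br)cc(OC)c2OCc2ccccc2)ccc1OCc1ccccc1 | intermediate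
13 | 1,3-bis(tert-butyldimethylsilyl) ether of 12 | COc1cc([C@@H](O[Si](C)(C)C(C)(C)C)[C@H](CO[Si](C)(C)C(C)(C)C)c2cc(Br)cc(OC)c2OCc2ccccc2)ccc1OCc1ccccc1 | intermediate
14 | [(2R,3S)-2-(4-benzyloxy-3-methoxyphenyl)-5-bromo-7-methoxy-2,3-dihydro-1-benzofuran-3-yl]methanol | Brc1cc(OC)c2c(c1)[C@@H](CO)[C@H](c1ccc(OCc3ccccc3)c(OC)c1)O2 | intermediate
15 | tert-butyldimethylsilyl ether of 14 | Brc1cc(OC)c2c(c1)[C@@H](CO[Si](C)(C)C(C)(C)C)[C@H](c1ccc(OCc3ccccc3)c(OC)c1)O2 | intermediate
16 | 5-lithio derivative of 15 | [Li]c1cc(OC)c2c(c1)[C@@H](CO[Si](C)(C)C(C)(C)C)[C@H](c1ccc(OCc3ccccc3)c(OC)c1)O2 | intermediate (not isolated)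
17 | [(2R,3S)-2-(4-benzyloxy-3-methoxyphenyl)-3-(tert-butyldimethylsilyloxymethyl)-7-methoxy-2,3-dihydro-1-benzofuran-5-yl]methanol | OCc1cc(OC)c2c(c1)[C@@H](CO[Si](C)(C)C(C)(C)C)[C@H](c1ccc(OCc3ccccc3)c(OC)c1)O2 | intermediate
18 | (2R,3S)-2-(4-benzyloxy-3-methoxyphenyl)-5-(bromomethyl)-3-(tert-butyldimethylsilyloxymethyl)-7-methoxy-2,3-dihydro-1-benzofuran | BrCc1cc(OC)c2c(c1)[C@@H](CO[Si](C)(C)C(C)(C)C)[C@H](c1ccc(OCc3ccccc3)c(OC)c1)O2 | intermediate
19 | (S)-epichlorohydrin | ClC[C@@H]1CO1 | starting material
20 | dimethyl malonate | COC(=O)CC(=O)OC | starting material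
21 | methyl (1R,5S)-2-oxo-3-oxabicyclo[3.1.0]hexane-1-carboxylate | O=C1OC[C@H]2C[C@@]12C(=O)OC | intermediate
22 | aryllithium from 13 (Li in place of Br) | COc1cc([C@@H](O[Si](C)(C)C(C)(C)C)[C@H](CO[Si](C)(C)C(C)(C)C)c2cc([Li])cc(OC)c2OCc2ccccc2)ccc1OCc1ccccc1 | intermediate (not isolated)
23 | arylmagnesium bromide from 13 | COc1cc([C@@H](O[Si](C)(C)C(C)(C)C)[C@H](CO[Si](C)(C)C(C)(C)C)c2cc([Mg]Br)cc(OC)c2OCc2ccccc2)ccc1OCc1ccccc1 | intermediate (not isolated)
24 | methyl (3R,4S)-4-{3-[(1S,2S)-1-(4-benzyloxy-3-methoxyphenyl)-1,3-bis(tert-butyldimethylsilyloxy)propan-2-yl]-4-benzyloxy-5-methoxybenzyl}-2-oxotetrahydrofuran-3-carboxylate | COc1cc([C@@H](O[Si](C)(C)C(C)(C)C)[C@H](CO[Si](C)(C)C(C)(C)C)c2cc(C[C@@H]3COC(=O)[C@H]3C(=O)OC)cc(OC)c2OCc2ccccc2)ccc1OCc1ccccc1 | intermediate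
25 | (4S)-4-{3-[(1S,2S)-1-(4-benzyloxy-3-methoxyphenyl)-1,3-bis(tert-butyldimethylsilyloxy)propan-2-yl]-4-benzyloxy-5-methoxybenzyl}dihydrofuran-2(3H)-one | COc1cc([C@@H](O[Si](C)(C)C(C)(C)C)[C@H](CO[Si](C)(C)C(C)(C)C)c2cc(C[C@@H]3COC(=O)C3)cc(OC)c2OCc2ccccc2)ccc1OCc1ccccc1 | intermediate
26 | lithium enolate of 25 | COc1cc([C@@H](O[Si](C)(C)C(C)(C)C)[C@H](CO[Si](C)(C)C(C)(C)C)c2cc(C[C@@H]3COC(O[Li])=C3)cc(OC)c2OCc2ccccc2)ccc1OCc1ccccc1 | intermediate (not isolated)
27 | tris(tert-butyldimethylsilyl) tris(benzyl) ether of the target, (3S,4S)-lactone | COc1cc([C@@H](O[Si](C)(C)C(C)(C)C)[C@H](CO[Si](C)(C)C(C)(C)C)c2cc(C[C@@H]3COC(=O)[C@H]3Cc3cc(OC)c4c(c3)[C@@H](CO[Si](C)(C)C(C)(C)C)[C@H](c3ccc(OCc5ccccc5)c(OC)c3)O4)cc(OC)c2OCc2ccccc2)ccc1OCc1ccccc1 | intermediate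
28 | tris(benzyl) ether of the target (three phenols benzylated, three hydroxyls free) | COc1cc([C@@H](O)[C@H](CO)c2cc(C[C@@H]3COC(=O)[C@H]3Cc3cc(OC)c4c(c3)[C@@H](CO)[C@H](c3ccc(OCc5ccccc5)c(OC)c3)O4)cc(OC)c2OCc2ccccc2)ccc1OCc1ccccc1 | intermediate
29 | (3S,4S)-3-{[(2R,3S)-2-(4-hydroxy-3-methoxyphenyl)-3-(hydroxymethyl)-7-methoxy-2,3-dihydro-1-benzofuran-5-yl]methyl}-4-{3-[(1S,2S)-1,3-dihydroxy-1-(4-hydroxy-3-methoxyphenyl)propan-2-yl]-4-hydroxy-5-methoxybenzyl}dihydrofuran-2(3H)-one (CNP0199264.1) | COc1cc([C@@H](O)[C@H](CO)c2cc(C[C@@H]3COC(=O)[C@H]3Cc3cc(OC)c4c(c3)[C@@H](CO)[C@H](c3ccc(O)c(OC)c3)O4)cc(OC)c2O)ccc1O | target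

**Count and risks**

Total step count: 19. Longest linear sequence: 13 steps (steps 2–9 and 15–19 from 3; the branch through steps 10–13 is equally long).

Steps most likely to fail:

Step 5 (the proposed method). The 1,2-diaryl alkene with its ortho sulfonate may not be accommodated by the confined acid, so turnover may be slow or facial discrimination poor, and acid-promoted alkene dimerisation may take over. The fallback uses known chemistry and sets out from 6. The classical Prins dioxane synthesis with paraformaldehyde and a catalytic achiral strong acid (TfOH in CH2Cl2), long used for β-substituted styrenes, should give the racemic trans-dioxane F1 with the same substrate control of regiochemistry and relative configuration. Separation of the enantiomers by preparative chromatography on a chiral stationary phase comes back to the route at 8.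

Step 6. The silyl triflate may ionise the electron-rich benzylic C7–O bond instead of the O–CH2–O carbon (loss of configuration at C7 or capture by the pyridine), or hydrolysis of the pyridinium intermediate may stall. The fallback sets out from 8. Acetolysis (Ac2O, catalytic TfOH, 0 °C), the classical way of opening Prins dioxanes, in which acylation of the less hindered primary-side oxygen directs cleavage to the acetal carbon, should give the acetoxymethyl ether acetate F2. Methanolysis (K2CO3, MeOH, rt), which leaves the aryl sulfonate alone, removes both acyl groups and the formaldehyde unit and comes back at 10.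

Step 15. Bromine–lithium exchange may be incomplete, the aryl metal may be quenched before copper transfer, or it may add to a carbonyl group of 21 instead of opening the cyclopropane. The fallback is a reductive cross-electrophile coupling that needs no aryl metal and sets out from 13. (S)-Paraconic acid F3 (from specialist suppliers or by resolution of the racemic acid) is reduced with BH3·SMe2 to (R)-4-(hydroxymethyl)dihydrofuran-2(3H)-one F4, which PPh3/I2/imidazole converts into (S)-4-(iodomethyl)dihydrofuran-2(3H)-one F5. Coupling of 13 with F5 (NiBr2(glyme), 4,4'-di-tert-butyl-2,2'-bipyridine, Zn, NaI, DMA, 60 °C) forms the same ring B–CH2 bond and comes back directly at 25, so that step 16 is not needed.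

Further compounds
F1 | step 5 | racemic trans-4-[4-(benzyloxy)-3-methoxyphenyl]-5-[5-bromo-3-methoxy-2-(tosyloxy)phenyl]-1,3-dioxane (both enantiomers) | COc1cc([C@H]3OCOC[C@@H]3c2cc(Br)cc(OC)c2OS(=O)(=O)c2ccc(C)cc2)ccc1OCc1ccccc1.COc1cc([C@@H]3OCOC[C@H]3c2cc(Br)cc(OC)c2OS(=O)(=O)c2ccc(C)cc2)ccc1OCc1ccccc1
F2 | step 6 | (1S,2S)-1-(acetoxymethoxy)-1-[4-(benzyloxy)-3-methoxyphenyl]-2-[5-bromo-3-methoxy-2-(tosyloxy)phenyl]propan-3-yl acetate | COc1cc([C@@H](OCOC(C)=O)[C@H](COC(C)=O)c2cc(Br)cc(OC)c2OS(=O)(=O)c2ccc(C)cc2)ccc1OCc1ccccc1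
F3 | step 15 | (S)-paraconic acid [(S)-5-oxotetrahydrofuran-3-carboxylic acid] | OC(=O)[C@@H]1COC(=O)C1
F4 | step 15 | (R)-4-(hydroxymethyl)dihydrofuran-2(3H)-one | OC[C@@H]1COC(=O)C1
F5 | step 15 | (S)-4-(iodomethyl)dihydrofuran-2(3H)-one | IC[C@@H]1COC(=O)C1
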